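The upper pyran ring (ring C: O1, C2, C3, C4, C4a, C8a) is a 3-unsubstituted 2,4-cis-2,4-diarylchroman whose C4 is bonded to C8 of a catechin unit. That ring is cut at O1–C2 and C3–C4 into an ortho-quinone methide (O1=C8a–C4a=C4, catechin-8-yl on C4) and a 3,4-dioxygenated styrene (C2=C3). One acid-catalysed oxa-[4+2] event closes the ring, rearomatises ring A and sets C2 and C4 cis under control of a chiral phosphoric acid. The precursor is an ortho-hydroxybenzhydrol made by adding 8-lithiated perbenzyl-(+)-catechin to a protected phloroglucinaldehyde; only its phloroglucinol ring carries a free phenol. Hydrogenolysis of nine benzyl ethers finishes the synthesis.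

Key step: step 9

Assumption: the phosphoric acid is used as the enantiomer that delivers the (2S,4S) adduct; the sense of induction on this hindered methide cannot be assigned in advance, both antipodes are available, and a pilot run shows which is needed.

"Penta-O-benzylcatechin-8-yl" below means (2R,3S)-3,5,7-tris(benzyloxy)-2-[3,4-bis(benzyloxy)phenyl]chroman-8-yl.

Step 1
Reactants: 1 (+)-catechin
Product: 2 5,7,3',4'-tetra-O-benzyl-(+)-catechin (2R,3S; free 3-OH)
Conditions: BnBr (4.4 equiv), K2CO3 (5 equiv), DMF, 0 °C to rt, Ar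
Reagents that add atoms: benzyl bromide, BrCc1ccccc1
Why: Williamson etherification with a carbonate base alkylates the four phenols only, since the secondary 3-OH is not deprotonated, and the mild conditions leave C2 and C3 untouched.

Step 2
Reactants: 2 5,7,3',4'-tetra-O-benzyl-(+)-catechin
Product: 3 3,5,7,3',4'-penta-O-benzyl-(+)-catechin (2R,3S)
Conditions: NaH (1.5 equiv), BnBr (1.3 equiv), DMF, 0 °C to rt
Reagents that add atoms: benzyl bromide, BrCc1ccccc1
Why: Williamson etherification of the sodium alkoxide of the one remaining alcohol removes the last acidic proton before the organolithium and acid steps, with retention at C3 because no bond to that center is broken.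

Step 3
Reactants: 3 3,5,7,3',4'-penta-O-benzyl-(+)-catechin
Product: 4 8-bromo-3,5,7,3',4'-penta-O-benzyl-(+)-catechin (2R,3S)
Conditions: NBS (1.05 equiv), CH2Cl2, −78 °C to rt, dark
Reagents that add atoms: N-bromosuccinimide, O=C1CCC(=O)N1Br
Why: Electrophilic aromatic bromination of the phloroglucinol-type ring of perbenzylated catechins with one equivalent of NBS is an established C8-selective reaction (C8 over C6), and without light or initiator the benzylic positions are not attacked.

Step 4
Reactants: 5 2,4,6-trihydroxybenzaldehyde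
Product: 6 2,4-bis(benzyloxy)-6-hydroxybenzaldehyde
Conditions: BnBr (2.05 equiv), K2CO3 (2.1 equiv), DMF, 0 °C to rt
Reagents that add atoms: benzyl bromide, BrCc1ccccc1
Why: Williamson etherification under stoichiometric control takes the most acidic 4-OH and then one ortho-OH, while the last ortho-OH is held in a hydrogen bond to the formyl oxygen and is the least nucleophilic.

Step 5
Reactants: 6 2,4-bis(benzyloxy)-6-hydroxybenzaldehyde
Product: 7 2,4-bis(benzyloxy)-6-(tert-butyldimethylsilyloxy)benzaldehyde
Conditions: TBSCl (1.3 equiv), imidazole (2.5 equiv), DMF, rt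
Reagents that add atoms: tert-butyldimethylsilyl chloride, CC(C)(C)[Si](C)(C)Cl
Why: Imidazole-promoted O-silylation masks the only acidic proton of the aldehyde partner as a silyl ether that tolerates an aryllithium and is later removed by fluoride without touching benzyl ethers.

Step 6
Reactants: 4 8-bromo-3,5,7,3',4'-penta-O-benzyl-(+)-catechin; 7 2,4-bis(benzyloxy)-6-(tert-butyldimethylsilyloxy)benzaldehyde
Product: 9 [2,4-bis(benzyloxy)-6-(tert-butyldimethylsilyloxy)phenyl](penta-O-benzylcatechin-8-yl)methanol (both carbinol epimers), via 8-lithio-penta-O-benzylcatechin 8 (not isolated)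
Conditions: t-BuLi (2.1 equiv), THF, −78 °C, 15 min; then 7 (1.3 equiv), −78 to −40 °C; aq NH4Cl at −78 °C
Reagents that add atoms: none
Why: Bromine–lithium exchange at −78 °C outruns any attack of t-BuLi on the benzyl ethers and the aryllithium flanked by two oxygens then undergoes 1,2-addition to the non-enolisable aldehyde, forming the future C4–C8 bond; the new carbinol center is formed without control, which is harmless because it becomes planar in step 9.

Step 7
Reactants: 9 [2,4-bis(benzyloxy)-6-(tert-butyldimethylsilyloxy)phenyl](penta-O-benzylcatechin-8-yl)methanol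
Product: 10 [2,4-bis(benzyloxy)-6-hydroxyphenyl](penta-O-benzylcatechin-8-yl)methanol (both carbinol epimers; used at once)
Conditions: TBAF (1.2 equiv), AcOH (1.2 equiv), THF, 0 °C, 30 min
Reagents that add atoms: none
Why: Fluoride-mediated desilylation of the aryl silyl ether, buffered with acetic acid so that neither base nor strong acid meets the ionisable benzhydrol, frees the single phenol that the methide needs.

Step 8
Reactants: 11 3,4-bis(benzyloxy)benzaldehyde
Product: 12 3,4-bis(benzyloxy)styrene
Conditions: MePPh3Br (1.3 equiv), KOtBu (1.25 equiv), THF, 0 °C to rt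
Reagents that add atoms: methyltriphenylphosphonium bromide, C[P+](c1ccccc1)(c1ccccc1)c1ccccc1.[Br-]
Why: Wittig methylenation of a non-enolisable aromatic aldehyde with the unstabilised ylide gives the terminal styrene, and the benzyl ethers are inert to the base.

Step 9
Reactants: 10 [2,4-bis(benzyloxy)-6-hydroxyphenyl](penta-O-benzylcatechin-8-yl)methanol; 12 3,4-bis(benzyloxy)styrene
Product: 14 (2S,4S)-5,7-bis(benzyloxy)-2-[3,4-bis(benzyloxy)phenyl]-4-(penta-O-benzylcatechin-8-yl)chroman, via ortho-quinone methide 13 (not isolated)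
Conditions: TRIP [3,3'-bis(2,4,6-triisopropylphenyl)-1,1'-binaphthyl-2,2'-diyl hydrogen phosphate] (10 mol%; antipode chosen for the (2S,4S) adduct), 12 (3 equiv), 5 Å MS, PhMe, 0 °C to rt
Reagents that add atoms: none
Why: The phosphoric acid protonates the benzylic hydroxyl of 10, water leaves to the sieves and methide 13 stays hydrogen-bonded to the phosphate through its carbonyl oxygen; the CH2 terminus of styrene 12 then bonds to the methide carbon (C3–C4) while the developing p-alkoxybenzylic carbon is captured by the oxygen (O1–C2), in a concerted but asynchronous inverse-electron-demand hetero-Diels–Alder reaction that restores the aromaticity of ring A. The closest known reaction type is the Brønsted-acid-catalysed oxa-[4+2] cycloaddition (chiral phosphoric acids included) of ortho-quinone methides, released from ortho-hydroxybenzhydrols, with electron-rich styrenes to give 2,4-cis-2,4-diarylchromans. The one ring that closes, the upper pyran (O1, C2, C3, C4, C4a, C8a), forms by [4+2] cycloaddition, four atoms from the methide and two from the styrene. C4 is set by the face of the methide that the bound chiral phosphate leaves open, and C2 follows as cis to C4 through the endo orientation of the styrene aryl group, a preference backed by thermodynamics because acid can reopen the O1–C2 bond and reclose it to the diequatorial cis isomer. The step needs chemoselectivity (only the phloroglucinol ring has a free phenol, so only it can form a methide and cyclise), regioselectivity (the polarised methide takes the nucleophilic CH2 terminus at C4, and the 4-to-8 linkage was fixed by the C8 bromide), cis selectivity and face selectivity; the last is the least secure, since the lower-unit stereocenters are remote and the flavan-8-yl group is twisted out of the methide plane, so it is handed to the catalyst, and the two carbinol epimers of 10 converge on the same planar methide.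

Step 10
Reactants: 14 nona-O-benzyl derivative of the target
Product: 15 (2S,4S)-2-(3,4-dihydroxyphenyl)-4-[(2R,3S)-2-(3,4-dihydroxyphenyl)-3,5,7-trihydroxychroman-8-yl]chroman-5,7-diol (CNP0180676.1)
Conditions: H2 (1 atm), Pd(OH)2/C (20 wt%), THF/MeOH/H2O, rt
Reagents that add atoms: none
Why: Heterogeneous catalytic hydrogenolysis (O-debenzylation) cleaves all nine O–CH2Ph bonds under neutral conditions, while the cyclic benzylic ethers at C2 of both flavan units and the C4–C8 bond are expected to survive at 1 atm as in perbenzylated flavan oligomers, and no stereocenter is touched.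

Compound list
1 | (+)-catechin, (2R,3S)-2-(3,4-dihydroxyphenyl)chroman-3,5,7-triol | Oc1cc(O)c2c(c1)O[C@H](c1ccc(O)c(O)c1)[C@@H](O)C2 | starting material
2 | 5,7,3',4'-tetra-O-benzyl-(+)-catechin (2R,3S) | C(c1ccccc1)Oc1cc(OCc3ccccc3)c2c(c1)O[C@H](c1ccc(OCc3ccccc3)c(OCc3ccccc3)c1)[C@@H](O)C2 | intermediate
3 | 3,5,7,3',4'-penta-O-benzyl-(+)-catechin (2R,3S) | C(c1ccccc1)Oc1cc(OCc3ccccc3)c2c(c1)O[C@H](c1ccc(OCc3ccccc3)c(OCc3ccccc3)c1)[C@@H](OCc1ccccc1)C2 | intermediate
4 | 8-bromo-3,5,7,3',4'-penta-O-benzyl-(+)-catechin (2R,3S) | Brc1c(OCc3ccccc3)cc(OCc3ccccc3)c2c1O[C@H](c1ccc(OCc3ccccc3)c(OCc3ccccc3)c1)[C@@H](OCc1ccccc1)C2 | intermediate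
5 | 2,4,6-trihydroxybenzaldehyde | O=Cc1c(O)cc(O)cc1O | starting material
6 | 2,4-bis(benzyloxy)-6-hydroxybenzaldehyde | O=Cc1c(O)cc(OCc2ccccc2)cc1OCc1ccccc1 | intermediate
7 | 2,4-bis(benzyloxy)-6-(tert-butyldimethylsilyloxy)benzaldehyde | O=Cc1c(O[Si](C)(C)C(C)(C)C)cc(OCc2ccccc2)cc1OCc1ccccc1 | intermediate
8 | 8-lithio-3,5,7,3',4'-penta-O-benzyl-(+)-catechin (2R,3S) | [Li]c1c(OCc3ccccc3)cc(OCc3ccccc3)c2c1O[C@H](c1ccc(OCc3ccccc3)c(OCc3ccccc3)c1)[C@@H](OCc1ccccc1)C2 | intermediate (not isolated)
9 | [2,4-bis(benzyloxy)-6-(tert-butyldimethylsilyloxy)phenyl](penta-O-benzylcatechin-8-yl)methanol, both carbinol epimers, catechin part (2R,3S) | OC(c1c(O[Si](C)(C)C(C)(C)C)cc(OCc2ccccc2)cc1OCc1ccccc1)c1c(OCc3ccccc3)cc(OCc3ccccc3)c2c1O[C@H](c1ccc(OCc3ccccc3)c(OCc3ccccc3)c1)[C@@H](OCc1ccccc1)C2 | intermediate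
10 | [2,4-bis(benzyloxy)-6-hydroxyphenyl](penta-O-benzylcatechin-8-yl)methanol, both carbinol epimers, catechin part (2R,3S) | OC(c1c(O)cc(OCc2ccccc2)cc1OCc1ccccc1)c1c(OCc3ccccc3)cc(OCc3ccccc3)c2c1O[C@H](c1ccc(OCc3ccccc3)c(OCc3ccccc3)c1)[C@@H](OCc1ccccc1)C2 | intermediate
11 | 3,4-bis(benzyloxy)benzaldehyde | O=Cc1ccc(OCc2ccccc2)c(OCc2ccccc2)c1 | starting material
12 | 3,4-bis(benzyloxy)styrene | C=Cc1ccc(OCc2ccccc2)c(OCc2ccccc2)c1 | intermediate
13 | (E)-3,5-bis(benzyloxy)-6-[(penta-O-benzylcatechin-8-yl)methylidene]cyclohexa-2,4-dien-1-one, the ortho-quinone methide (aryl anti to C=O; the geometry is labile under acid) | O=C1C=C(OCc2ccccc2)C=C(OCc2ccccc2)/C1=C\c1c(OCc3ccccc3)cc(OCc3ccccc3)c2c1O[C@H](c1ccc(OCc3ccccc3)c(OCc3ccccc3)c1)[C@@H](OCc1ccccc1)C2 | intermediate (not isolated)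
14 | (2S,4S)-5,7-bis(benzyloxy)-2-[3,4-bis(benzyloxy)phenyl]-4-[(2R,3S)-3,5,7-tris(benzyloxy)-2-[3,4-bis(benzyloxy)phenyl]chroman-8-yl]chroman | C(c1ccccc1)Oc1cc(OCc3ccccc3)c2c(c1)O[C@H](c1ccc(OCc3ccccc3)c(OCc3ccccc3)c1)C[C@@H]2c1c(OCc3ccccc3)cc(OCc3ccccc3)c2c1O[C@H](c1ccc(OCc3ccccc3)c(OCc3ccccc3)c1)[C@@H](OCc1ccccc1)C2 | intermediate
15 | (2S,4S)-2-(3,4-dihydroxyphenyl)-4-[(2R,3S)-2-(3,4-dihydroxyphenyl)-3,5,7-trihydroxychroman-8-yl]chroman-5,7-diol, CNP0180676.1 | Oc1cc(O)c2c(c1)O[C@H](c1ccc(O)c(O)c1)C[C@@H]2c1c(O)cc(O)c2c1O[C@H](c1ccc(O)c(O)c1)[C@@H](O)C2 | target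

Total step count: 10. Longest linear sequence: 7 steps from (+)-catechin (steps 1, 2, 3, 6, 7, 9, 10).

Steps most likely to fail

Step 9. The catalyst may discriminate the two faces of the methide only weakly against the bias of the chiral flavan-8-yl group. Addition to a strongly stabilised, doubly ortho-flanked methide may also be slow enough for the styrene to oligomerise or the methide to self-condense. The fallback sets out from 10 and returns at 14, making the two ring bonds in separate operations. Commercial 3',4'-bis(benzyloxy)acetophenone is converted (TMSOTf, Et3N, CH2Cl2, 0 °C) into the silyl enol ether 1-[3,4-bis(benzyloxy)phenyl]-1-(trimethylsilyloxy)ethene F1. Methide 13 is generated from 10 with catalytic diphenyl phosphate, (PhO)2P(O)OH, in CH2Cl2 at 0 °C and trapped by Mukaiyama–Michael addition of F1. This forms the C3–C4 bond and gives, after aqueous work-up, the ketone 3-[2,4-bis(benzyloxy)-6-hydroxyphenyl]-1-[3,4-bis(benzyloxy)phenyl]-3-(penta-O-benzylcatechin-8-yl)propan-1-one F2 as both epimers at the new methine. NaBH4 (THF/MeOH, 0 °C) reduces it to the diol 3-[2,4-bis(benzyloxy)-6-hydroxyphenyl]-1-[3,4-bis(benzyloxy)phenyl]-3-(penta-O-benzylcatechin-8-yl)propan-1-ol F3. Cyclodehydration with catalytic PPTS in CH2Cl2 then closes O1–C2 through the p-alkoxybenzylic cation under thermodynamic control, which should place the two aryl groups cis. The two cis diastereomers differ in the configuration of the whole upper unit against the fixed catechin and would be separated by chromatography to reach 14. Catalyst control at C4 is given up, but conjugate addition to ortho-quinone methides and cyclodehydration of 3-(2-hydroxyaryl)-1,3-diarylpropanols are both established.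

Step 6. Carbon–carbon bond formation between two doubly ortho-substituted partners may stall, the aryllithium may be protonated back to 3, and the lithium alkoxide may trigger a silyl shift from the phenolic to the benzylic oxygen. The shift is harmless for step 7 but troublesome for purification. The fallback sets out from 4 and returns at 10, reversing the roles of the partners and bypassing 7 and 9. Bromide 4 is lithiated as before and quenched with DMF to give the aldehyde 3,5,7,3',4'-penta-O-benzyl-(+)-catechin-8-carbaldehyde F4. Phenylboronic-acid-templated ortho-hydroxyalkylation of commercial 3,5-bis(benzyloxy)phenol with F4 (PhB(OH)2, catalytic propionic acid, PhMe, reflux with water removal) gives the cyclic boronate 5,7-bis(benzyloxy)-2-phenyl-4-(penta-O-benzylcatechin-8-yl)-4H-1,3,2-benzodioxaborin F5. Transesterification with propane-1,3-diol (THF, rt) releases 10. The aryl–carbon bond is formed by delivery inside the boron template, the two ortho positions of the phenol are equivalent by symmetry, and no silyl group is involved.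

Step 4. Over-alkylation to the tribenzyl ether, C-benzylation of the phloroglucinol ring and a near-statistical mixture may make isolation inefficient. The fallback sets out from 5 and returns at 6. Exhaustive O-benzylation (BnBr 3.5 equiv, K2CO3, DMF, 60 °C) gives 2,4,6-tris(benzyloxy)benzaldehyde F6. Chelation-directed mono-debenzylation of one ether ortho to the formyl group with MgBr2·OEt2 (PhMe/Et2O, reflux) then returns 6. The two ortho ethers are equivalent, the para ether cannot chelate, and the first cleavage deactivates the aldehyde towards a second.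

Further compounds
F1 | step 9 | 1-[3,4-bis(benzyloxy)phenyl]-1-(trimethylsilyloxy)ethene | C=C(O[Si](C)(C)C)c1ccc(OCc2ccccc2)c(OCc2ccccc2)c1
F2 | step 9 | 3-[2,4-bis(benzyloxy)-6-hydroxyphenyl]-1-[3,4-bis(benzyloxy)phenyl]-3-(penta-O-benzylcatechin-8-yl)propan-1-one, both C3 epimers | O=C(CC(c1c(O)cc(OCc2ccccc2)cc1OCc1ccccc1)c1c(OCc3ccccc3)cc(OCc3ccccc3)c2c1O[C@H](c1ccc(OCc3ccccc3)c(OCc3ccccc3)c1)[C@@H](OCc1ccccc1)C2)c1ccc(OCc2ccccc2)c(OCc2ccccc2)c1
F3 | step 9 | 3-[2,4-bis(benzyloxy)-6-hydroxyphenyl]-1-[3,4-bis(benzyloxy)phenyl]-3-(penta-O-benzylcatechin-8-yl)propan-1-ol, all epimers at C1 and C3 | OC(CC(c1c(O)cc(OCc2ccccc2)cc1OCc1ccccc1)c1c(OCc3ccccc3)cc(OCc3ccccc3)c2c1O[C@H](c1ccc(OCc3ccccc3)c(OCc3ccccc3)c1)[C@@H](OCc1ccccc1)C2)c1ccc(OCc2ccccc2)c(OCc2ccccc2)c1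
F4 | step 6 | 3,5,7,3',4'-penta-O-benzyl-(+)-catechin-8-carbaldehyde (2R,3S) | O=Cc1c(OCc3ccccc3)cc(OCc3ccccc3)c2c1O[C@H](c1ccc(OCc3ccccc3)c(OCc3ccccc3)c1)[C@@H](OCc1ccccc1)C2
F5 | step 6 | 5,7-bis(benzyloxy)-2-phenyl-4-(penta-O-benzylcatechin-8-yl)-4H-1,3,2-benzodioxaborin, both C4 epimers | c1ccccc1B1Oc2cc(OCc3ccccc3)cc(OCc3ccccc3)c2C(O1)c1c(OCc3ccccc3)cc(OCc3ccccc3)c2c1O[C@H](c1ccc(OCc3ccccc3)c(OCc3ccccc3)c1)[C@@H](OCc1ccccc1)C2
F6 | step 4 | 2,4,6-tris(benzyloxy)benzaldehyde | O=Cc1c(OCc2ccccc2)cc(OCc2ccccc2)cc1OCc1ccccc1
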